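**Plan**

1. Units are numbered 1–4 from the catechin end to the terminal epicatechin. Retrosynthesis: global hydrogenolysis (16 benzyl ethers, 3 aryl bromides), then the interflavan bonds are cut: C4(unit 2)–C8(unit 3) first (2+2), then C4(unit 1)–C6(unit 2) and C4(unit 3)–C8(unit 4).
2. All three epicatechin units, terminal unit 4 included, derive from one de novo intermediate, tetra-O-benzylepicatechin 12. Its ring C is cut at C3–C4 (nitro-aldol) and O1–C2 (oxa-Michael) back to a ring-A salicylaldehyde and a ring-B nitrostyrene. Unit 1 comes from (+)-catechin.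
3. Enabling feature: O1 and C4 are ortho substituents of ring A (on C8a and C4a), and C3 lies between benzylic C2 and C4. A formyl group as C4 next to the free O1 phenol, plus a nitro group on C3, lets the phenoxide add to C2 and the C3 nitronate close ring C onto C4; the nitro group is later exchanged for the C3 oxygen.
4. Forward: ring C (steps 1–4), then 12 (step 5), then donor 13, dimer 14 (units 3–4), capped thio donor 16 (unit 2) and capped catechin donor 20 (unit 1), then dimer 21 (4α→6, forced by the C8 bromine), tetramer 22 and the target.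
5. Stereochemistry: C2/C3 of the epicatechin units from a catalyst-controlled dynamic kinetic resolution of ketone 11; C2/C3 of unit 1 from (+)-catechin; each C4 from attack on the C4 cation anti to the 3-OH (4β for epicatechin, 4α for catechin).

Key step: step 3

Assumption 1: the hand of the ruthenium catalyst in step 5 is chosen to give the (2R,3R) alcohol; the hand is checked on the first run against the sign of rotation of natural-series material.
Assumption 2: the 4-(2-ethoxyethoxy) and 4-arylthio groups are drawn as the expected epimers; C4 of these donors becomes planar on ionisation, so their configuration does not affect the route.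

**Route**

Step 1
Reactants: 1 3,5-bis(benzyloxy)phenol
Product: 3 4,6-bis(benzyloxy)-2-hydroxybenzaldehyde, via ortho-hydroxymethyl phenol 2 (not isolated)
Conditions: (CH2O)n, MgCl2, Et3N, MeCN, reflux; aq. HCl work-up
Reagents that add atoms: paraformaldehyde (as formaldehyde) C=O
Why: Magnesium phenoxide-directed ortho-hydroxymethylation followed by hydride transfer to a second formaldehyde (ortho-selective formylation of phenols) should place the future C4 carbon next to the O1 phenol; the two ortho positions of 1 are equivalent and the para position is not attacked.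

Step 2
Reactants: 4 3,4-bis(benzyloxy)benzaldehyde
Product: 5 (E)-1,2-bis(benzyloxy)-4-(2-nitrovinyl)benzene
Conditions: MeNO2, NH4OAc, AcOH, 100 °C
Reagents that add atoms: nitromethane C[N+](=O)[O-]
Why: Henry condensation with dehydration should give the thermodynamically favoured (E)-β-nitrostyrene, which carries ring B, C2 and the nitro-activated C3.

Step 3
Reactants: 3 4,6-bis(benzyloxy)-2-hydroxybenzaldehyde; 5 (E)-1,2-bis(benzyloxy)-4-(2-nitrovinyl)benzene
Product: 8 rac-5,7-bis(benzyloxy)-2-[3,4-bis(benzyloxy)phenyl]-3-nitro-2H-chromene, via oxa-Michael adduct 6 (not isolated), via nitro-aldol adduct 7 (not isolated)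
Conditions: DABCO (0.5 equiv), MeCN, 60 °C
Reagents that add atoms: none
Why: DABCO generates the phenoxide of 3, which adds reversibly to the benzylic alkene carbon of 5 (oxa-Michael, O1–C2) to give nitronate 6, whose carbon C3 attacks the neighbouring formyl carbon C4 (intramolecular Henry reaction) to give 7, and E1cB loss of water to the conjugated nitroalkene 8 drives the reversible sequence forward. The closest known reaction type is the amine-mediated oxa-Michael/Henry/dehydration cascade of salicylaldehydes with β-nitrostyrenes to 2-aryl-3-nitro-2H-chromenes. Ring C is closed by the C3–C4 bond in the 6-exo-trig mode (6-enolexo with respect to the nitronate). The one stereocentre left in 8, C2, is deliberately formed racemic, since it becomes epimerisable in ketone 11 and is set together with C3 by the catalyst of step 5. The step needs conjugate addition through the phenol oxygen rather than through the electron-rich ring carbons, and C-attack of the nitronate on the aldehyde: the single free phenol ortho to the formyl group fixes the regiochemistry, only the C-adduct can dehydrate, and the nitro group makes C3 nucleophilic without irreversible loss of O1 (a retro-oxa-Michael merely returns 3 and 5). The nitro group and the C3=C4 unsaturation are the helpers removed in step 4.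

Step 4
Reactants: 8 rac-5,7-bis(benzyloxy)-2-[3,4-bis(benzyloxy)phenyl]-3-nitro-2H-chromene
Product: 11 rac-5,7-bis(benzyloxy)-2-[3,4-bis(benzyloxy)phenyl]chroman-3-one, via chroman-3-one oxime 9 (not isolated), via chroman-3-imine 10 (not isolated)
Conditions: Fe powder, AcOH/H2O, 80 °C, N2
Reagents that add atoms: water O
Why: Iron in acetic acid should reduce the conjugated nitroalkene through the oxime to the imine, which hydrolyses to the C3 ketone (reductive Nef reaction), leaving C4 as CH2 and the benzyl ethers untouched; the loss of configuration at C2 is of no consequence.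

Step 5
Reactants: 11 rac-5,7-bis(benzyloxy)-2-[3,4-bis(benzyloxy)phenyl]chroman-3-one
Product: 12 (2R,3R)-5,7,3',4'-tetra-O-benzylepicatechin
Conditions: RuCl(TsDPEN)(p-cymene) (2 mol %, enantiomer chosen for 12), HCO2H/Et3N (2:5), DMF, 35 °C, degassed; recrystallisation
Reagents that add atoms: none
Why: The α-aryl-α-aryloxy ketone racemises at C2 through its enol in the amine-rich formate medium while the chiral ruthenium hydride reduces one enantiomer faster and delivers hydride to C3 anti to the C2 aryl group (asymmetric transfer hydrogenation with dynamic kinetic resolution of an α-aryl cyclic ketone), so the 2,3-cis (2R,3R) alcohol should be set at both centres by the catalyst.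

Step 6
Reactants: 12 (2R,3R)-5,7,3',4'-tetra-O-benzylepicatechin
Product: 13 4β-(2-ethoxyethoxy)-5,7,3',4'-tetra-O-benzylepicatechin
Conditions: DDQ, 2-ethoxyethanol, CH2Cl2, rt
Reagents that add atoms: 2-ethoxyethanol CCOCCO
Why: DDQ abstracts hydride from C4, which is benzylic to the electron-rich ring A, and the resulting quinone methide is trapped by the alcohol anti to the C2 aryl group (oxidative C4 alkoxylation of benzyl-protected flavan-3-ols); the 3-OH and the benzyl ethers should survive.

Step 7
Reactants: 13 4β-(2-ethoxyethoxy)-5,7,3',4'-tetra-O-benzylepicatechin; 12 (2R,3R)-5,7,3',4'-tetra-O-benzylepicatechin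
Product: 14 octa-O-benzyl epicatechin-(4β→8)-epicatechin (octa-O-benzylprocyanidin B2)
Conditions: TMSOTf (cat.), CH2Cl2, −78 °C; 12 in threefold excess, surplus recovered
Reagents that add atoms: none
Why: The Lewis acid ionises the C4 ether of 13 and the C4 cation is attacked by C8 of 12, the most nucleophilic ring-A position, from the face anti to the 3-OH and the C2 aryl group (Friedel–Crafts-type flavan-4-yl cation coupling), which should give the 4β→8 bond; excess 12 suppresses chain extension.

Step 8
Reactants: 13 4β-(2-ethoxyethoxy)-5,7,3',4'-tetra-O-benzylepicatechin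
Product: 15 8-bromo-4β-(2-ethoxyethoxy)-5,7,3',4'-tetra-O-benzylepicatechin
Conditions: NBS (1.0 equiv), CH2Cl2, −40 °C to 0 °C
Reagents that add atoms: N-bromosuccinimide O=C1CCC(=O)N1Br
Why: Electrophilic aromatic bromination should occur at C8, the most reactive ring-A position of benzylated flavan-3-ols, which blocks C8 so that this unit can later react only at C6.

Step 9
Reactants: 15 8-bromo-4β-(2-ethoxyethoxy)-5,7,3',4'-tetra-O-benzylepicatechin
Product: 16 8-bromo-4β-(2,6-dimethylphenylthio)-5,7,3',4'-tetra-O-benzylepicatechin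
Conditions: 2,6-Me2C6H3SH, BF3·OEt2, CH2Cl2, −78 °C to −30 °C
Reagents that add atoms: 2,6-dimethylbenzenethiol Cc1cccc(C)c1S
Why: Lewis acid-mediated SN1 exchange of the C4 ether for the thiol (thiolysis of a flavan-4-yl ether), the thiol entering trans to the 3-OH, should install a soft, hindered leaving group that is inert to the hard Lewis acid of step 13.

Step 10
Reactants: 17 (+)-catechin
Product: 18 (2R,3S)-5,7,3',4'-tetra-O-benzylcatechin
Conditions: BnBr, K2CO3, DMF, 0 °C to rt
Reagents that add atoms: benzyl bromide BrCc1ccccc1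
Why: Williamson etherification should take place at the four phenols, which are far more acidic than the secondary 3-OH; C2 and C3 come unchanged from the natural product.

Step 11
Reactants: 18 (2R,3S)-5,7,3',4'-tetra-O-benzylcatechin
Product: 19 4β-(2-ethoxyethoxy)-5,7,3',4'-tetra-O-benzylcatechin
Conditions: DDQ, 2-ethoxyethanol, CH2Cl2, rt
Reagents that add atoms: 2-ethoxyethanol CCOCCO
Why: As in step 6, hydride abstraction from C4 by DDQ and trapping of the quinone methide by the alcohol (oxidative C4 alkoxylation) should give the C4 ether donor.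

Step 12
Reactants: 19 4β-(2-ethoxyethoxy)-5,7,3',4'-tetra-O-benzylcatechin
Product: 20 6,8-dibromo-4β-(2-ethoxyethoxy)-5,7,3',4'-tetra-O-benzylcatechin
Conditions: NBS (2.1 equiv), CH2Cl2, 0 °C to rt
Reagents that add atoms: N-bromosuccinimide O=C1CCC(=O)N1Br
Why: Twofold electrophilic aromatic bromination should fill C8 and then C6, so that ring A of this donor can no longer act as a nucleophile toward its own C4 cation.

Step 13
Reactants: 20 6,8-dibromo-4β-(2-ethoxyethoxy)-5,7,3',4'-tetra-O-benzylcatechin; 16 8-bromo-4β-(2,6-dimethylphenylthio)-5,7,3',4'-tetra-O-benzylepicatechin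
Product: 21 6,8-dibromo-tetra-O-benzylcatechin-(4α→6)-[8-bromo-4β-(2,6-dimethylphenylthio)-tetra-O-benzylepicatechin]
Conditions: BF3·OEt2, CH2Cl2, −78 °C to −30 °C; 16 in excess, surplus recovered
Reagents that add atoms: none
Why: The hard Lewis acid should ionise only the C4 ether of 20, and the cation is attacked by C6 of 16 (its only free ring-A position, C8 being brominated) anti to the 3-OH of the catechin unit to give the 4α→6 bond (orthogonally activated Friedel–Crafts-type coupling); the ortho methyl groups shield the sulfur of 16 from ionisation and from thio-group transfer.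

Step 14
Reactants: 21 6,8-dibromo-tetra-O-benzylcatechin-(4α→6)-[8-bromo-4β-(2,6-dimethylphenylthio)-tetra-O-benzylepicatechin]; 14 octa-O-benzyl epicatechin-(4β→8)-epicatechin
Product: 22 brominated hexadeca-O-benzyl tetramer
Conditions: AgBF4, 2,6-di-tert-butyl-4-methylpyridine, THF, −40 °C to 0 °C, dark; 14 in twofold excess
Reagents that add atoms: none
Why: Monovalent silver binds the sulfide and releases the C4 cation of the lower unit of 21, which should be attacked by C8 of the upper unit of 14 from the face anti to the 3-OH and the C2 aryl group to give the 4β→8 bond (thiophile-promoted flavan-4-yl cation coupling); 21 has no free nucleophilic ring-A position and the pyridine base holds the acid released.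

Step 15
Reactants: 22 brominated hexadeca-O-benzyl tetramer
Product: 23 CNP0228086.1
Conditions: H2 (1 atm), Pd(OH)2/C, NaOAc, THF/MeOH/H2O, rt
Reagents that add atoms: none
Why: Hydrogenolysis should cleave the sixteen benzyl ethers and the three aryl C–Br bonds in one operation, with NaOAc buffering the HBr so that the acid-labile interflavan bonds and all stereocentres survive.

**Compound list**

1 | 3,5-bis(benzyloxy)phenol | Oc1cc(OCc2ccccc2)cc(OCc2ccccc2)c1 | starting material
2 | 3,5-bis(benzyloxy)-2-(hydroxymethyl)phenol (formed as its magnesium phenoxide, not isolated) | OCc1c(O)cc(OCc2ccccc2)cc1OCc1ccccc1 | intermediate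
3 | 4,6-bis(benzyloxy)-2-hydroxybenzaldehyde | O=Cc1c(O)cc(OCc2ccccc2)cc1OCc1ccccc1 | intermediate
4 | 3,4-bis(benzyloxy)benzaldehyde | O=Cc1ccc(OCc2ccccc2)c(OCc2ccccc2)c1 | starting material
5 | (E)-1,2-bis(benzyloxy)-4-(2-nitrovinyl)benzene | [O-][N+](=O)/C=C/c1ccc(OCc2ccccc2)c(OCc2ccccc2)c1 | intermediate
6 | rac-4,6-bis(benzyloxy)-2-{1-[3,4-bis(benzyloxy)phenyl]-2-nitroethoxy}benzaldehyde (oxa-Michael adduct, formed as its nitronate, not isolated) | O=Cc1c(OC(C[N+](=O)[O-])c2ccc(OCc3ccccc3)c(OCc3ccccc3)c2)cc(OCc2ccccc2)cc1OCc1ccccc1 | intermediate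
7 | 5,7-bis(benzyloxy)-2-[3,4-bis(benzyloxy)phenyl]-3-nitrochroman-4-ol (nitro-aldol adduct, mixture of racemic diastereomers, not isolated) | OC1c2c(OCc3ccccc3)cc(OCc3ccccc3)cc2OC(c2ccc(OCc3ccccc3)c(OCc3ccccc3)c2)C1[N+](=O)[O-] | intermediate
8 | rac-5,7-bis(benzyloxy)-2-[3,4-bis(benzyloxy)phenyl]-3-nitro-2H-chromene | [O-][N+](=O)C1=Cc2c(OCc3ccccc3)cc(OCc3ccccc3)cc2OC1c1ccc(OCc2ccccc2)c(OCc2ccccc2)c1 | intermediate
9 | rac-5,7-bis(benzyloxy)-2-[3,4-bis(benzyloxy)phenyl]chroman-3-one oxime (not isolated) | ON=C1Cc2c(OCc3ccccc3)cc(OCc3ccccc3)cc2OC1c1ccc(OCc2ccccc2)c(OCc2ccccc2)c1 | intermediate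
10 | rac-5,7-bis(benzyloxy)-2-[3,4-bis(benzyloxy)phenyl]chroman-3-imine (not isolated) | N=C1Cc2c(OCc3ccccc3)cc(OCc3ccccc3)cc2OC1c1ccc(OCc2ccccc2)c(OCc2ccccc2)c1 | intermediate
11 | rac-5,7-bis(benzyloxy)-2-[3,4-bis(benzyloxy)phenyl]chroman-3-one | O=C1Cc2c(OCc3ccccc3)cc(OCc3ccccc3)cc2OC1c1ccc(OCc2ccccc2)c(OCc2ccccc2)c1 | intermediate
12 | (2R,3R)-5,7,3',4'-tetra-O-benzylepicatechin | O(Cc9ccccc9)c1cc(OCc9ccccc9)c2c(c1)O[C@H](c1ccc(OCc9ccccc9)c(OCc9ccccc9)c1)[C@H](O)C2 | intermediate
13 | 4β-(2-ethoxyethoxy)-5,7,3',4'-tetra-O-benzylepicatechin | O(Cc9ccccc9)c1cc(OCc9ccccc9)c2c(c1)O[C@H](c1ccc(OCc9ccccc9)c(OCc9ccccc9)c1)[C@H](O)[C@H]2OCCOCC | intermediate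
14 | octa-O-benzyl epicatechin-(4β→8)-epicatechin (units 3 and 4) | O(Cc9ccccc9)c1cc(OCc9ccccc9)c2c(c1)O[C@H](c1ccc(OCc9ccccc9)c(OCc9ccccc9)c1)[C@H](O)[C@H]2c1c(OCc9ccccc9)cc(OCc9ccccc9)c3c1O[C@H](c1ccc(OCc9ccccc9)c(OCc9ccccc9)c1)[C@H](O)C3 | intermediate
15 | 8-bromo-4β-(2-ethoxyethoxy)-5,7,3',4'-tetra-O-benzylepicatechin | O(Cc9ccccc9)c1cc(OCc9ccccc9)c2c(c1Br)O[C@H](c1ccc(OCc9ccccc9)c(OCc9ccccc9)c1)[C@H](O)[C@H]2OCCOCC | intermediate
16 | 8-bromo-4β-(2,6-dimethylphenylthio)-5,7,3',4'-tetra-O-benzylepicatechin | O(Cc9ccccc9)c1cc(OCc9ccccc9)c2c(c1Br)O[C@H](c1ccc(OCc9ccccc9)c(OCc9ccccc9)c1)[C@H](O)[C@H]2Sc1c(C)cccc1C | intermediate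
17 | (+)-catechin, (2R,3S) | Oc1cc(O)c2c(c1)O[C@H](c1ccc(O)c(O)c1)[C@@H](O)C2 | starting material
18 | (2R,3S)-5,7,3',4'-tetra-O-benzylcatechin | O(Cc9ccccc9)c1cc(OCc9ccccc9)c2c(c1)O[C@H](c1ccc(OCc9ccccc9)c(OCc9ccccc9)c1)[C@@H](O)C2 | intermediate
19 | 4β-(2-ethoxyethoxy)-5,7,3',4'-tetra-O-benzylcatechin | O(Cc9ccccc9)c1cc(OCc9ccccc9)c2c(c1)O[C@H](c1ccc(OCc9ccccc9)c(OCc9ccccc9)c1)[C@@H](O)[C@H]2OCCOCC | intermediate
20 | 6,8-dibromo-4β-(2-ethoxyethoxy)-5,7,3',4'-tetra-O-benzylcatechin | O(Cc9ccccc9)c1c(Br)c(OCc9ccccc9)c2c(c1Br)O[C@H](c1ccc(OCc9ccccc9)c(OCc9ccccc9)c1)[C@@H](O)[C@H]2OCCOCC | intermediate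
21 | 6,8-dibromo-tetra-O-benzylcatechin-(4α→6)-[8-bromo-4β-(2,6-dimethylphenylthio)-tetra-O-benzylepicatechin] (units 1 and 2) | O(Cc9ccccc9)c1c(Br)c(OCc9ccccc9)c2c(c1Br)O[C@H](c1ccc(OCc9ccccc9)c(OCc9ccccc9)c1)[C@@H](O)[C@@H]2c1c(OCc9ccccc9)c(Br)c2c(c1OCc9ccccc9)[C@H](Sc1c(C)cccc1C)[C@@H](O)[C@@H](c1ccc(OCc9ccccc9)c(OCc9ccccc9)c1)O2 | intermediate
22 | brominated hexadeca-O-benzyl tetramer | O(Cc9ccccc9)c1c(Br)c(OCc9ccccc9)c2c(c1Br)O[C@H](c1ccc(OCc9ccccc9)c(OCc9ccccc9)c1)[C@@H](O)[C@@H]2c1c(OCc9ccccc9)c(Br)c2c(c1OCc9ccccc9)[C@H](c1c(OCc9ccccc9)cc(OCc9ccccc9)c3c1O[C@H](c1ccc(OCc9ccccc9)c(OCc9ccccc9)c1)[C@H](O)[C@H]3c1c(OCc9ccccc9)cc(OCc9ccccc9)c3c1O[C@H](c1ccc(OCc9ccccc9)c(OCc9ccccc9)c1)[C@H](O)C3)[C@@H](O)[C@@H](c1ccc(OCc9ccccc9)c(OCc9ccccc9)c1)O2 | intermediate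
23 | CNP0228086.1 | Oc1cc(O)c2c(c1)O[C@H](c1ccc(O)c(O)c1)[C@@H](O)[C@@H]2c1c(O)cc2c(c1O)[C@H](c1c(O)cc(O)c3c1O[C@H](c1ccc(O)c(O)c1)[C@H](O)[C@H]3c1c(O)cc(O)c3c1O[C@H](c1ccc(O)c(O)c1)[C@H](O)C3)[C@@H](O)[C@@H](c1ccc(O)c(O)c1)O2 | target

**Summary**

Total step count: 15.
Longest linear sequence: 10 steps (steps 1, 3, 4, 5, 6, 8, 9, 13, 14, 15; compound 1 to compound 23).

**Steps most likely to fail**

Step 5. The risk is that C2 epimerisation is too slow relative to hydride transfer, or that the catalyst discriminates poorly between the enantiomers of the ketone or its faces, so that enantiomeric purity erodes or trans alcohol forms. The fallback sets out from 11 and replaces catalyst control by substrate control plus resolution. Reduction with LiBH(s-Bu)3 in THF at −78 °C should deliver hydride anti to the C2 aryl group and give the racemic 2,3-cis alcohol, that is 12 together with its mirror image (2S,3S)-5,7,3',4'-tetra-O-benzylepicatechin F1. The enantiomers are separated by preparative chromatography on a cellulose tris(3,5-dimethylphenylcarbamate) phase. The (2R,3R) component re-enters the route at 12, and F1 is oxidised back to 11 with Dess–Martin periodinane and recycled.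

Step 13. The risk is that attack by the hindered, bromine-deactivated C6 position is slow, so that the cation decays, facial selectivity at C4 of the catechin unit erodes, or the thio group of the acceptor is ionised or transferred under the hard Lewis acid.

Step 14. The risk is incomplete activation of the hindered aryl sulfide, attack at a competing ring-A position of the dimeric acceptor (C6 of either unit of 14), or acid-induced scrambling of interflavan bonds. The fallback replaces the 2+2 union by a 2+1+1 sequence and sets out from 21 and 13. Activation of 21 with AgBF4 and 2,6-di-tert-butyl-4-methylpyridine in the presence of the monomeric acceptor 13 should give the trimer hexa... dodeca-O-benzyl-6,8-dibromocatechin-(4α→6)-8-bromoepicatechin-(4β→8)-[4β-(2-ethoxyethoxy)epicatechin] F2; 13 has a single strongly nucleophilic position (C8) and an ether that silver does not touch. F2 is then ionised with TMSOTf in CH2Cl2 at −78 °C in the presence of excess 12, whose C8 selectivity is that of step 7, and the sequence returns to the route at 22.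

Further compounds
F1 | step 5 | (2S,3S)-5,7,3',4'-tetra-O-benzylepicatechin | O(Cc9ccccc9)c1cc(OCc9ccccc9)c2c(c1)O[C@@H](c1ccc(OCc9ccccc9)c(OCc9ccccc9)c1)[C@@H](O)C2
F2 | step 14 | dodeca-O-benzyl-6,8-dibromocatechin-(4α→6)-8-bromoepicatechin-(4β→8)-[4β-(2-ethoxyethoxy)epicatechin] | O(Cc9ccccc9)c1c(Br)c(OCc9ccccc9)c2c(c1Br)O[C@H](c1ccc(OCc9ccccc9)c(OCc9ccccc9)c1)[C@@H](O)[C@@H]2c1c(OCc9ccccc9)c(Br)c2c(c1OCc9ccccc9)[C@H](c1c(OCc9ccccc9)cc(OCc9ccccc9)c3c1O[C@H](c1ccc(OCc9ccccc9)c(OCc9ccccc9)c1)[C@H](O)[C@H]3OCCOCC)[C@@H](O)[C@@H](c1ccc(OCc9ccccc9)c(OCc9ccccc9)c1)O2
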